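**Strategy.** Elemane numbering: C10 is the quaternary carbon, C9 carries the acetate, C8 the lactone oxygen, C6 the angelate, C5 the acrolein unit. In the cyclohexane, O–C8–C7–C11(=C13H2) of the lactone and O–C6–C5–C4(=C3H2) are two homoallylic-alcohol retrons set head to tail, so the ring is cut at C7–C8 and C5–C6. In one pot the allylindium from a chiral 3-(bromomethyl)-5-menthyloxybutenolide adds to the C8 aldehyde of an acyclic (Z)-allylboronate. Translactonisation then frees the hidden C6 aldehyde, which the boronate traps. Cyclohexane, trans-lactone, both exo-methylenes and stereocentres C5–C8 arise together.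

Key step: step 11

Assumption: butenolide 15, the enantiomer of the more common (5R)-l-menthyloxy compound, is taken as purchasable. Otherwise it is made from furfural by photo-oxygenation and acetalisation with (+)-menthol.

Step 1
Reactants: 1 (tert-butyldimethylsilyloxy)acetaldehyde; 2 2-(triphenyl-λ5-phosphanylidene)propanal
Product: 3 (2E)-4-[(tert-butyldimethylsilyl)oxy]-2-methylbut-2-enal
Conditions: toluene, 90 °C
Reagents that add atoms: none
Why: Wittig olefination with a stabilised ylide should give the E-enal, which places C5 (formyl carbon) trans to C8 across the future C9–C10 bond.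

Step 2
Reactants: 3 enal; 4 vinylmagnesium bromide (CH2=CHMgBr)
Product: 5 rac-(4E)-6-[(tert-butyldimethylsilyl)oxy]-4-methylhexa-1,4-dien-3-ol
Conditions: THF, −78 °C; then water
Reagents that add atoms: none
Why: Grignard 1,2-addition to the enal; the new carbinol centre is racemic, is resolved in step 3 and is destroyed in step 4.

Step 3
Reactants: 5 racemic dienol
Product: 6 (1R)-1-[(2R,3R)-3-{[(tert-butyldimethylsilyl)oxy]methyl}-2-methyloxiran-2-yl]prop-2-en-1-ol
Conditions: Ti(OiPr)4 (10 mol %), D-(−)-diisopropyl tartrate (13 mol %), t-BuOOH (0.45 equiv), 4 Å MS, CH2Cl2, −20 °C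
Reagents that add atoms: tert-butyl hydroperoxide, CC(C)(C)OO
Why: Sharpless kinetic resolution: with the D-(−)-tartrate the (R)-alcohol should be epoxidised fast at its trisubstituted alkene (the vinyl group is far slower), which sets the (2R,3R)-epoxide and hence C9 and the face of C10, while (S)-5 stays behind and is separated.

Step 4
Reactants: 6 epoxy alcohol
Product: 8 (2S,3R)-1-[(tert-butyldimethylsilyl)oxy]-3-formyl-3-methylpent-4-en-2-yl acetate, via hydroxy aldehyde 7 (not isolated)
Conditions: BF3·OEt2 (20 mol %), CH2Cl2, −78 °C; then pyridine, Ac2O, DMAP (cat.), −78 to 0 °C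
Reagents that add atoms: acetic anhydride, CC(=O)OC(C)=O
Why: Semipinacol rearrangement of a 2,3-epoxy alcohol: the epoxide opens at tertiary C10 while the vinyl group migrates from the carbinol carbon anti to the leaving oxygen (inversion at C10, retention at C9, carbinol carbon becomes the C5 aldehyde), and aldol 7 is acetylated in the same flask before retro-aldol cleavage can set in.

Step 5
Reactants: 8 acetoxy aldehyde; 9 ethyltriphenylphosphonium iodide
Product: 10 (2S,3S,4Z)-1-[(tert-butyldimethylsilyl)oxy]-3-ethenyl-5-iodo-3-methylhex-4-en-2-yl acetate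
Conditions: 9, n-BuLi, THF, rt; I2, −78 °C; NaN(SiMe3)2, −20 °C; then 8, −78 to −20 °C
Reagents that add atoms: iodine, [I][I]
Why: Stork–Zhao-type Wittig olefination with the α-iodo ylide should give the (Z)-iodoalkene (iodine cis to C10) under kinetic control, and the aldehyde has no α-hydrogen, so neither epimerisation nor β-elimination of acetate is possible.

Step 6
Reactants: 10 (Z)-alkenyl iodide; 11 2-(iodomethyl)-4,4,5,5-tetramethyl-1,3,2-dioxaborolane
Product: 12 (2S,3S,4Z)-1-[(tert-butyldimethylsilyl)oxy]-3-ethenyl-3,5-dimethyl-6-(4,4,5,5-tetramethyl-1,3,2-dioxaborolan-2-yl)hex-4-en-2-yl acetate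
Conditions: 11, Zn dust, THF, rt; then 10, Pd(PPh3)4 (5 mol %), THF, 40 °C
Reagents that add atoms: none
Why: Negishi cross-coupling of an alkenyl iodide with the α-boryl alkylzinc reagent proceeds with retention of alkene geometry, so CH2Bpin ends cis to C10, and the neutral conditions spare acetate and silyl ether.

Step 7
Reactants: 12 silyl ether
Product: 13 (2S,3S,4Z)-3-ethenyl-1-hydroxy-3,5-dimethyl-6-(4,4,5,5-tetramethyl-1,3,2-dioxaborolan-2-yl)hex-4-en-2-yl acetate
Conditions: camphorsulfonic acid (10 mol %), MeOH–CH2Cl2 1:1, 0 °C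
Reagents that add atoms: none
Why: Acid-catalysed methanolysis removes a primary TBS ether selectively, and the cold, base-free medium should suppress 1,2-acetyl migration and leave the pinacol boronate intact.

Step 8
Reactants: 13 primary alcohol
Product: 14 (2S,3S,4Z)-3-ethenyl-3,5-dimethyl-1-oxo-6-(4,4,5,5-tetramethyl-1,3,2-dioxaborolan-2-yl)hex-4-en-2-yl acetate
Conditions: Dess–Martin periodinane, pyridine, CH2Cl2, 0 °C; used at once
Reagents that add atoms: none
Why: Dess–Martin oxidation is neutral and fast, so C9 is not epimerised, and 14 cannot allylate itself because the γ-carbon C5 and the aldehyde C8 would have to close a four-membered ring.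

Step 9
Reactants: 15 (5S)-5-{[(1S,2R,5S)-5-methyl-2-(propan-2-yl)cyclohexyl]oxy}furan-2(5H)-one
Product: 18 (5S)-3-(hydroxymethyl)-5-{[(1S,2R,5S)-5-methyl-2-(propan-2-yl)cyclohexyl]oxy}furan-2(5H)-one, via selenide 16 (not isolated), via selenoxide 17 (not isolated)
Conditions: PhLi, Se powder, THF, 0 °C (gives PhSeLi); 15, −60 °C; CH2O gas; then H2O2 (30 %), pyridine, 0 °C
Reagents that add atoms: formaldehyde, C=O
Why: Selenolate-mediated Morita–Baylis–Hillman-type hydroxymethylation: PhSeLi adds to C4 of the butenolide anti to the menthyloxy group, the enolate takes up formaldehyde at C3, and selenoxide syn-elimination towards the acidic C3–H restores the butenolide without touching the acetal stereocentre.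

Step 10
Reactants: 18 allylic alcohol
Product: 19 (5S)-3-(bromomethyl)-5-{[(1S,2R,5S)-5-methyl-2-(propan-2-yl)cyclohexyl]oxy}furan-2(5H)-one
Conditions: CBr4, PPh3, CH2Cl2, 0 °C
Reagents that add atoms: carbon tetrabromide, BrC(Br)(Br)Br
Why: Appel reaction converts the primary allylic alcohol into the bromide under neutral conditions that leave the acid- and base-sensitive acetal centre unchanged.

Step 11
Reactants: 14 aldehyde (Z)-allylboronate; 19 bromomethyl menthyloxybutenolide
Product: 23 9α-acetoxy-6β-hydroxyelema-1,3,11(13)-trien-12,8α-olide (5αH,7αH,8βH, 10β-methyl), via Barbier adduct 20 (not isolated), via formyl lactone 21 (not isolated), via borate 22 (not isolated)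
Conditions: In powder (1.1 equiv), 19 (1.05 equiv), THF–H2O 4:1, 0 °C to rt; then Sc(OTf)3 (10 mol %), 40 °C
Reagents that add atoms: none
Why: Proposed new method: indium inserts into the C–Br bond of 19 and the allylindium adds through its ring carbon C7 to aldehyde C8 of 14 in a closed chair (C7–C8 bond, 20); the C8 hydroxyl then attacks pseudoester carbonyl C12 (5-exo-trig acyl transfer that closes the 8,12-lactone), the expelled C6 hemiacetal loses menthol to give aldehyde 21, and its (Z)-allylboronate adds through C5 to C6 (6-exo-trig closure of the cyclohexane through a bicyclic Zimmerman–Traxler chair, C5–C6 bond, 22, hydrolysed to 23). The closest known reactions are the zinc- or indium-mediated Barbier allylation of aldehydes with 3-(bromomethyl)furan-2(5H)-one followed by translactonisation, and the intramolecular allylboration of ω-oxo allylboronates; what is new is their relay through an acetal that hides the second aldehyde until the first bond and the lactone exist. C7 is set by attack anti to the menthyloxy group on the neighbouring acetal carbon, and C8 by the chair with the ring-locked E-type allyl geometry (anti adduct, hence trans-lactone), reinforced by the Cornforth or polar Felkin–Anh preference of the α-acetoxy aldehyde for the 8,9-anti diol pattern. C5 and C6 are set on the trans-lactone template, which allows only the chair with the C7 and C8 substituents equatorial: the C4 unit goes equatorial because the axial site at C5 is blocked by the axial C9 acetate, and the Z-boronate (CH2B cis to C10) then forces the C6 oxygen axial, cis to the C4 unit. The step needs chemoselectivity between two allyl donors and two aldehydes: the boronate of 14 is flanked by quaternary C10 and is slow in any intermolecular reaction while the allylindium is fast, and surplus allylindium is hydrolysed by the aqueous medium before Sc(OTf)3 starts the unmasking.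

Step 12
Reactants: 23 hydroxy lactone; 24 angelic acid [(2Z)-2-methylbut-2-enoic acid]
Product: 25 9α-acetoxy-6β-angeloyloxyelema-1,3,11(13)-trien-12,8α-olide
Conditions: 24, 2,4,6-trichlorobenzoyl chloride, Et3N, toluene, rt; then 23, 80 °C (no DMAP)
Reagents that add atoms: none
Why: Yamaguchi-type mixed-anhydride esterification without nucleophilic catalyst is the established way to acylate hindered secondary alcohols with angelic acid without Z-to-E isomerisation, and C6–OH is the only free hydroxyl.

Step 13
Reactants: 25 angelate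
Product: 27 CNP0228039.1, 9α-acetoxy-6β-angeloyloxy-15-oxoelema-1,3,11(13)-trien-12,8α-olide, via allylic alcohol 26 (not isolated)
Conditions: SeO2 (1.5 equiv), 1,4-dioxane, 70 °C
Reagents that add atoms: selenium dioxide, O=[Se]=O
Why: Riley allylic oxidation (ene reaction, [2,3]-shift, then oxidation of the allylic alcohol): the isopropenyl group is the only electron-rich alkene with allylic hydrogens (the vinyl group has none, methylene lactone and angelate are electron-poor), so its methyl group should become the C15 aldehyde.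

**Compound list**
1 | (tert-butyldimethylsilyloxy)acetaldehyde | O=CCO[Si](C)(C)C(C)(C)C | starting material
2 | 2-(triphenyl-λ5-phosphanylidene)propanal | CC(C=O)=P(c1ccccc1)(c1ccccc1)c1ccccc1 | starting material
3 | (2E)-4-[(tert-butyldimethylsilyl)oxy]-2-methylbut-2-enal | O=C/C(C)=C/CO[Si](C)(C)C(C)(C)C | intermediate
4 | vinylmagnesium bromide | C=C[Mg]Br | starting material
5 | rac-(4E)-6-[(tert-butyldimethylsilyl)oxy]-4-methylhexa-1,4-dien-3-ol | C=CC(O)/C(C)=C/CO[Si](C)(C)C(C)(C)C | intermediate
6 | (1R)-1-[(2R,3R)-3-{[(tert-butyldimethylsilyl)oxy]methyl}-2-methyloxiran-2-yl]prop-2-en-1-ol | C=C[C@@H](O)[C@@]1(C)O[C@@H]1CO[Si](C)(C)C(C)(C)C | intermediate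
7 | (2R,3S)-4-[(tert-butyldimethylsilyl)oxy]-2-ethenyl-3-hydroxy-2-methylbutanal | C=C[C@](C=O)(C)[C@H](O)CO[Si](C)(C)C(C)(C)C | intermediate
8 | (2S,3R)-1-[(tert-butyldimethylsilyl)oxy]-3-formyl-3-methylpent-4-en-2-yl acetate | C=C[C@](C=O)(C)[C@H](OC(C)=O)CO[Si](C)(C)C(C)(C)C | intermediate
9 | ethyltriphenylphosphonium iodide | CC[P+](c1ccccc1)(c1ccccc1)c1ccccc1.[I-] | starting material
10 | (2S,3S,4Z)-1-[(tert-butyldimethylsilyl)oxy]-3-ethenyl-5-iodo-3-methylhex-4-en-2-yl acetate | C=C[C@](/C=C(\I)C)(C)[C@H](OC(C)=O)CO[Si](C)(C)C(C)(C)C | intermediate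
11 | 2-(iodomethyl)-4,4,5,5-tetramethyl-1,3,2-dioxaborolane | ICB1OC(C)(C)C(C)(C)O1 | starting material
12 | (2S,3S,4Z)-1-[(tert-butyldimethylsilyl)oxy]-3-ethenyl-3,5-dimethyl-6-(pinacolatoboryl)hex-4-en-2-yl acetate | C=C[C@](/C=C(\CB1OC(C)(C)C(C)(C)O1)C)(C)[C@H](OC(C)=O)CO[Si](C)(C)C(C)(C)C | intermediate
13 | (2S,3S,4Z)-3-ethenyl-1-hydroxy-3,5-dimethyl-6-(pinacolatoboryl)hex-4-en-2-yl acetate | C=C[C@](/C=C(\CB1OC(C)(C)C(C)(C)O1)C)(C)[C@H](OC(C)=O)CO | intermediate
14 | (2S,3S,4Z)-3-ethenyl-3,5-dimethyl-1-oxo-6-(pinacolatoboryl)hex-4-en-2-yl acetate | C=C[C@](/C=C(\CB1OC(C)(C)C(C)(C)O1)C)(C)[C@H](OC(C)=O)C=O | intermediate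
15 | (5S)-5-(d-menthyloxy)furan-2(5H)-one | O=C1C=C[C@H](O1)O[C@H]2C[C@@H](C)CC[C@@H]2C(C)C | starting material
16 | 3,4-trans-4,5-trans 3-(hydroxymethyl)-5-(d-menthyloxy)-4-(phenylselanyl)oxolan-2-one | O=C1[C@@H](CO)[C@H]([Se]c2ccccc2)[C@H](O1)O[C@H]3C[C@@H](C)CC[C@@H]3C(C)C | intermediate
17 | selenoxide of 16 | O=C1[C@@H](CO)[C@H]([Se](=O)c2ccccc2)[C@H](O1)O[C@H]3C[C@@H](C)CC[C@@H]3C(C)C | intermediate
18 | (5S)-3-(hydroxymethyl)-5-(d-menthyloxy)furan-2(5H)-one | O=C1C(CO)=C[C@H](O1)O[C@H]2C[C@@H](C)CC[C@@H]2C(C)C | intermediate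
19 | (5S)-3-(bromomethyl)-5-(d-menthyloxy)furan-2(5H)-one | O=C1C(CBr)=C[C@H](O1)O[C@H]2C[C@@H](C)CC[C@@H]2C(C)C | intermediate
20 | Barbier adduct: C8 alcohol whose C7 sits in the α-methylene menthyl-acetal lactone, C8 chain trans to the menthyloxy group | C=C[C@](/C=C(\CB1OC(C)(C)C(C)(C)O1)C)(C)[C@H](OC(C)=O)[C@H](O)[C@H]2C(=C)C(=O)O[C@@H]2O[C@H]3C[C@@H](C)CC[C@@H]3C(C)C | intermediate
21 | trans-β-formyl-α-methylene-γ-butyrolactone that carries the (Z)-allylboronate chain at C8 | C=C[C@](/C=C(\CB1OC(C)(C)C(C)(C)O1)C)(C)[C@H](OC(C)=O)[C@@H]2OC(=O)C(=C)[C@H]2C=O | intermediate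
22 | 6-O-pinacolboryl ether of 23 | C=C[C@]1(C)[C@H](OC(C)=O)[C@@H]2OC(=O)C(=C)[C@H]2[C@@H](OB3OC(C)(C)C(C)(C)O3)[C@H]1C(=C)C | intermediate
23 | 9α-acetoxy-6β-hydroxyelema-1,3,11(13)-trien-12,8α-olide | C=C[C@]1(C)[C@H](OC(C)=O)[C@@H]2OC(=O)C(=C)[C@H]2[C@@H](O)[C@H]1C(=C)C | intermediate
24 | angelic acid | C/C=C(/C)C(=O)O | starting material
25 | 9α-acetoxy-6β-angeloyloxyelema-1,3,11(13)-trien-12,8α-olide | C=C[C@]1(C)[C@H](OC(C)=O)[C@@H]2OC(=O)C(=C)[C@H]2[C@@H](OC(=O)/C(C)=C\C)[C@H]1C(=C)C | intermediate
26 | 15-hydroxy derivative of 25 | C=C[C@]1(C)[C@H](OC(C)=O)[C@@H]2OC(=O)C(=C)[C@H]2[C@@H](OC(=O)/C(C)=C\C)[C@H]1C(=C)CO | intermediate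
27 | CNP0228039.1 | C=C[C@]1(C)[C@H](OC(C)=O)[C@@H]2OC(=O)C(=C)[C@H]2[C@@H](OC(=O)/C(C)=C\C)[C@H]1C(=C)C=O | target

Total steps: 13. Longest linear sequence: 11 steps (steps 1–8 and 11–13).

**Steps most likely to fail**

Step 11. Several processes may go wrong.
- The allylindium may lose the menthyloxy group by 1,4-elimination before it meets the aldehyde.
- Surplus allylindium may over-add to the freed C6 aldehyde.
- The acyl transfer may stall.
- The Lewis acid may ionise the acetal, so that C5–C6 forms before the acyl transfer and the lactone ends on the C6 oxygen.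

The fallback sets out from 19 and 14 and comes back at 23. Bromide 19 is borylated by palladium-catalysed allylic borylation (B2pin2, Pd2(dba)3 cat., toluene, 50 °C) to (5S)-5-(d-menthyloxy)-3-[(pinacolatoboryl)methyl]furan-2(5H)-one F1. F1 and 14 are then combined with Sc(OTf)3 (10 mol %) in toluene at 0 °C to rt, followed by aqueous work-up. This is the known Lewis-acid-catalysed allylboration of aldehydes with 2-alkoxycarbonyl allylboronates with lactonisation in the flask. No reducing metal and no highly reactive allylmetal are present, and the ring-locked geometry reacts through the same closed chair. The lactonisation again frees aldehyde 21 for the second allylboration, so both ring bonds still form in one flask.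

Step 5. The neopentyl-type aldehyde may be olefinated slowly, the ylide may lose iodine (giving the iodine-free alkene), or Z-selectivity may erode. The fallback sets out from 8 and comes back at 12. Ramirez dibromo-olefination (CBr4, PPh3, CH2Cl2, 0 °C) gives (2S,3S)-5,5-dibromo-1-[(tert-butyldimethylsilyl)oxy]-3-ethenyl-3-methylpent-4-en-2-yl acetate F2. Negishi methylation (MeZnCl, PdCl2(DPEphos) cat., THF, 0 °C) replaces selectively the less hindered bromine trans to C10 and gives the (4Z)-5-bromohex-4-ene analogue of 10, F3. A second Negishi coupling with the zinc reagent from 11 (Pd(P(t-Bu)3)2 cat., THF, rt) proceeds with retention and gives 12.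

Step 13. The oxidation may go too far, may attack the angelate methyl groups, may isomerise the angelate from Z to E at 70 °C, or may halt at the allylic alcohol stage. The fallback sets out from 25 and comes back at 27. Ene-type allylic chlorination of the isopropenyl group with hypochlorous acid (Ca(OCl)2, solid CO2, CH2Cl2–H2O, 0 °C) gives the 15-chloro derivative of 25, F4. Kornblum-type oxidation with N-methylmorpholine N-oxide (NaI cat., MeCN, rt) then gives the aldehyde 27 at room temperature and without selenium.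

**Further compounds**
F1 | step 11 | (5S)-5-(d-menthyloxy)-3-[(pinacolatoboryl)methyl]furan-2(5H)-one | O=C1C(CB3OC(C)(C)C(C)(C)O3)=C[C@H](O1)O[C@H]2C[C@@H](C)CC[C@@H]2C(C)C
F2 | step 5 | (2S,3S)-5,5-dibromo-1-[(tert-butyldimethylsilyl)oxy]-3-ethenyl-3-methylpent-4-en-2-yl acetate | C=C[C@](C=C(Br)Br)(C)[C@H](OC(C)=O)CO[Si](C)(C)C(C)(C)C
F3 | step 5 | (2S,3S,4Z)-5-bromo-1-[(tert-butyldimethylsilyl)oxy]-3-ethenyl-3-methylhex-4-en-2-yl acetate | C=C[C@](/C=C(\Br)C)(C)[C@H](OC(C)=O)CO[Si](C)(C)C(C)(C)C
F4 | step 13 | 9α-acetoxy-6β-angeloyloxy-15-chloroelema-1,3,11(13)-trien-12,8α-olide | C=C[C@]1(C)[C@H](OC(C)=O)[C@@H]2OC(=O)C(=C)[C@H]2[C@@H](OC(=O)/C(C)=C\C)[C@H]1C(=C)CCl
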